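## Retrosynthetic overview

1. Target 28 ⇐ bis-TIPS ether 27 (buffered fluoride); the C2–aryl bond and the (2S) centre ⇐ Rh-catalysed asymmetric 1,4-addition of boronic acid 24 to chromone 26.
2. 26 ⇐ Negishi sp3–sp2 coupling of 8-iodochromone 13 with (S)-lavandulylzinc iodide 25; the three building blocks carry 14, 10 and 9 of the 33 heavy atoms of the target.
3. 13 ⇐ resorcinol: mono-methylation, MOM ether, Ir C–H borylation/oxidation (third oxygen), TIPS ether, ortho-lithiation/acetylation, enaminone ring closure, C8 iodination.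
4. 25 ⇐ Evans deconjugative α-prenylation of a senecioyl imide (sets the lavandulyl centre), LiBH4, iodination; 24 ⇐ 3-methoxyphenol by TIPS-blocked ortho-lithiation/borylation.
5. Ring order: both benzene rings come from resorcinol; the pyranone ring is closed in step 6 and becomes the chromanone ring in the last coupling (step 15).

Assumption: the recoverable Evans auxiliary, the ligands and the boron, silicon and halogen sources are treated as reagents; only compounds that deliver skeleton atoms to the target are numbered as starting materials.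

## Route

Step 1
Reactants: 1 resorcinol
Product: 2 3-methoxyphenol
Conditions: Me2SO4 (1.0 equiv), NaOH, H2O/toluene, 40 °C; unreacted 1 recycled
Reagents that add atoms: dimethyl sulfate COS(=O)(=O)OC
Why: Statistical Williamson mono-O-methylation of a symmetrical diphenol (about 50%), the mono-ether being separated from the diether by base extraction and from resorcinol by water washing.

Step 2
Reactants: 2 3-methoxyphenol
Product: 3 1-methoxy-3-(methoxymethoxy)benzene
Conditions: MOMCl, i-Pr2NEt, CH2Cl2, 0 °C → rt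
Reagents that add atoms: chloromethyl methyl ether COCCl
Why: O-alkylation to the MOM acetal, which protects the future ring oxygen O1 and later serves as the ortho-directing group.

Step 3
Reactants: 3 1-methoxy-3-(methoxymethoxy)benzene
Product: 5 3-methoxy-5-(methoxymethoxy)phenol, via pinacol boronate 4 (not isolated)
Conditions: [Ir(OMe)(cod)]2 (1.5 mol%), dtbpy (3 mol%), B2pin2 (0.6 equiv), THF, 80 °C; then aq. NaOH, H2O2, 0 °C → rt
Reagents that add atoms: bis(pinacolato)diboron CC1(C)OB(OC1(C)C)B1OC(C)(C)C(C)(C)O1; hydrogen peroxide OO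
Why: Sterically controlled Ir-catalysed C–H borylation attacks only the C–H meta to both alkoxy groups, and boronate oxidation then gives the phenol (one-pot borylation/oxidation).

Step 4
Reactants: 5 3-methoxy-5-(methoxymethoxy)phenol
Product: 6 [3-methoxy-5-(methoxymethoxy)phenoxy]tri(propan-2-yl)silane
Conditions: TIPSCl, imidazole, DMF, rt
Reagents that add atoms: chlorotri(propan-2-yl)silane CC(C)[Si](Cl)(C(C)C)C(C)C
Why: Silylation of the phenol; the bulky non-coordinating TIPS ether protects the future 7-OH and shields its two ortho positions from lithiation.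

Step 5
Reactants: 6 [3-methoxy-5-(methoxymethoxy)phenoxy]tri(propan-2-yl)silane; 7 N-methoxy-N-methylacetamide
Product: 9 1-[2-methoxy-6-(methoxymethoxy)-4-(triisopropylsilyloxy)phenyl]ethan-1-one, via aryllithium 8 (not isolated)
Conditions: n-BuLi (1.2 equiv), THF, 0 °C, 1 h; then 7, −78 → 0 °C; H2O
Reagents that add atoms: n-butyllithium [Li]CCCC (supplies the lithium of 8)
Why: Directed ortho-metalation occurs at the only C–H flanked by two coordinating groups (OMe and OMOM), and the aryllithium gives the methyl ketone by Weinreb ketone synthesis without over-addition.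

Step 6
Reactants: 9 1-[2-methoxy-6-(methoxymethoxy)-4-(triisopropylsilyloxy)phenyl]ethan-1-one; 10 N,N-dimethylformamide dimethyl acetal
Product: 12 5-methoxy-7-(triisopropylsilyloxy)-4H-chromen-4-one, via enaminone 11 (not isolated)
Conditions: 10 (3 equiv), toluene, 100 °C; evaporate; then HCl (2 M in MeOH), CH2Cl2, rt, 1 h
Reagents that add atoms: none
Why: Enaminone condensation, then acid cleaves the carbonyl-flanked MOM ether and the freed phenol closes the pyranone by addition–elimination of dimethylamine (enaminone chromone synthesis); the aryl TIPS ether survives brief dilute acid.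

Step 7
Reactants: 12 5-methoxy-7-(triisopropylsilyloxy)-4H-chromen-4-one
Product: 13 8-iodo-5-methoxy-7-(triisopropylsilyloxy)-4H-chromen-4-one
Conditions: NIS (1.1 equiv), TFA (0.3 equiv), MeCN, 0 °C → rt
Reagents that add atoms: N-iodosuccinimide O=C1CCC(=O)N1I
Why: Electrophilic aromatic iodination goes to C8, which is para to the strongly donating 5-OMe, whereas C6 is para only to the weakly donating pyranone oxygen, as is usual for 5,7-dialkoxychromones.

Step 8
Reactants: 14 3-methylbut-2-enoyl chloride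
Product: 15 (4S)-4-benzyl-3-(3-methylbut-2-enoyl)-1,3-oxazolidin-2-one
Conditions: (S)-4-benzyloxazolidin-2-one, n-BuLi, THF, −78 °C; then 14, −78 → 0 °C
Reagents that add atoms: (4S)-4-benzyl-1,3-oxazolidin-2-one O=C1N[C@@H](Cc2ccccc2)CO1
Why: N-acylation of the lithiated Evans auxiliary by the acid chloride.

Step 9
Reactants: 15 (4S)-4-benzyl-3-(3-methylbut-2-enoyl)-1,3-oxazolidin-2-one; 16 1-bromo-3-methylbut-2-ene (prenyl bromide)
Product: 18 (4S)-4-benzyl-3-[(2S)-5-methyl-2-(prop-1-en-2-yl)hex-4-enoyl]-1,3-oxazolidin-2-one, via sodium dienolate 17 (not isolated)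
Conditions: NaHMDS (1.05 equiv), THF, −78 °C; then 16 (3 equiv), −78 → −40 °C
Reagents that add atoms: sodium bis(trimethylsilyl)amide C[Si](C)(C)N([Na])[Si](C)(C)C (supplies the sodium of 17)
Why: γ-Deprotonation gives the chelated (Z)-dienolate, which is alkylated at Cα on the face opposite the benzyl group (deconjugative Evans alkylation), setting the (2S) centre with dr ≥ 95:5; the minor isomer is removed by chromatography.

Step 10
Reactants: 18 (4S)-4-benzyl-3-[(2S)-5-methyl-2-(prop-1-en-2-yl)hex-4-enoyl]-1,3-oxazolidin-2-one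
Product: 19 (2S)-5-methyl-2-(prop-1-en-2-yl)hex-4-en-1-ol ((S)-lavandulol)
Conditions: LiBH4, H2O (1.1 equiv), Et2O, 0 °C
Reagents that add atoms: none
Why: Reductive cleavage of the imide at the exocyclic carbonyl gives the primary alcohol without touching the stereocentre, and the auxiliary is recovered.

Step 11
Reactants: 19 (2S)-5-methyl-2-(prop-1-en-2-yl)hex-4-en-1-ol
Product: 20 (3S)-3-(iodomethyl)-2,6-dimethylhepta-1,5-diene ((S)-lavandulyl iodide)
Conditions: PPh3, imidazole, I2 (premixed), CH2Cl2, 0 °C → rt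
Reagents that add atoms: iodine II
Why: Appel-type (Garegg–Samuelsson) iodination at the primary carbon; premixing leaves no free iodine for the alkenes, and the β-stereocentre is not involved.

Step 12
Reactants: 2 3-methoxyphenol
Product: 21 (3-methoxyphenoxy)tri(propan-2-yl)silane
Conditions: TIPSCl, imidazole, DMF, rt
Reagents that add atoms: chlorotri(propan-2-yl)silane CC(C)[Si](Cl)(C(C)C)C(C)C
Why: Silylation of the phenol gives a fluoride-labile protecting group that also blocks lithiation next to it.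

Step 13
Reactants: 21 (3-methoxyphenoxy)tri(propan-2-yl)silane
Product: 24 [2-methoxy-4-(triisopropylsilyloxy)phenyl]boronic acid, via aryllithium 22 (not isolated), via lithium arylborate 23 (not isolated)
Conditions: n-BuLi, TMEDA, Et2O, 0 °C → rt, 3 h; B(Oi-Pr)3, −78 °C → rt; aq. HCl to pH 5–6
Reagents that add atoms: n-butyllithium [Li]CCCC (supplies the lithium of 22 and 23); triisopropyl borate CC(C)OB(OC(C)C)OC(C)C; water O
Why: Methoxy-directed ortho-lithiation takes place at C6 (para to OTIPS) because the site between the two oxygens is shielded by the TIPS group, and borate trapping with mild hydrolysis gives the boronic acid.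

Step 14
Reactants: 20 (3S)-3-(iodomethyl)-2,6-dimethylhepta-1,5-diene; 13 8-iodo-5-methoxy-7-(triisopropylsilyloxy)-4H-chromen-4-one
Product: 26 5-methoxy-8-[(2R)-5-methyl-2-(prop-1-en-2-yl)hex-4-en-1-yl]-7-(triisopropylsilyloxy)-4H-chromen-4-one, via alkylzinc iodide 25 (not isolated)
Conditions: Zn dust (TMSCl/BrCH2CH2Br-activated), LiCl, THF, 40 °C; then 13, Pd2(dba)3 (2.5 mol%), SPhos (10 mol%), THF/NMP, 45 °C
Reagents that add atoms: zinc [Zn] (supplies the zinc of 25)
Why: Zinc insertion into the primary C–I bond followed by Negishi sp3–sp2 cross-coupling, in which the bulky biarylphosphine lets reductive elimination outrun β-hydride elimination; the stereocentre is untouched and its descriptor changes from S to R only through CIP priorities.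

Step 15
Reactants: 26 5-methoxy-8-[(2R)-5-methyl-2-(prop-1-en-2-yl)hex-4-en-1-yl]-7-(triisopropylsilyloxy)-4H-chromen-4-one; 24 [2-methoxy-4-(triisopropylsilyloxy)phenyl]boronic acid
Product: 27 (2S)-5-methoxy-2-[2-methoxy-4-(triisopropylsilyloxy)phenyl]-8-[(2R)-5-methyl-2-(prop-1-en-2-yl)hex-4-en-1-yl]-7-(triisopropylsilyloxy)-2,3-dihydro-4H-chromen-4-one
Conditions: [Rh(OH)(cod)]2 (2.5 mol%) premixed with (S)-MeO-F12-BIPHEP (6 mol%), 24 (3 equiv), CH2Cl2/H2O (10:1), 30 °C
Reagents that add atoms: none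
Why: Hayashi–Miyaura Rh-catalysed asymmetric 1,4-addition to the chromone under catalyst control, where the (S)-biaryl diphosphine is expected to deliver the aryl group to the face giving (2S) (same sense as (S)-BINAP giving (S)-3-arylcyclohexanone, to be confirmed by CD); the neutral medium keeps the flavanone from ring-opening.

Step 16
Reactants: 27 (2S)-5-methoxy-2-[2-methoxy-4-(triisopropylsilyloxy)phenyl]-8-[(2R)-5-methyl-2-(prop-1-en-2-yl)hex-4-en-1-yl]-7-(triisopropylsilyloxy)-2,3-dihydro-4H-chromen-4-one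
Product: 28 (2S)-7-hydroxy-2-(4-hydroxy-2-methoxyphenyl)-5-methoxy-8-[(2R)-5-methyl-2-(prop-1-en-2-yl)hex-4-en-1-yl]-2,3-dihydro-4H-chromen-4-one ((2S)-2'-methoxykurarinone)
Conditions: TBAF (2.4 equiv), AcOH (2.6 equiv), THF, 0 °C → rt
Reagents that add atoms: none
Why: Fluoride-driven cleavage of both aryl silyl ethers; acetic acid buffering prevents base-induced retro-oxa-Michael epimerisation at C2, and no acid strong enough to cyclise the lavandulyl alkenes onto 7-OH is present.

## Compound list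

1 | resorcinol | Oc1cccc(O)c1 | starting material
2 | 3-methoxyphenol | COc1cccc(O)c1 | intermediate
3 | 1-methoxy-3-(methoxymethoxy)benzene | COCOc1cccc(OC)c1 | intermediate
4 | 2-[3-methoxy-5-(methoxymethoxy)phenyl]-4,4,5,5-tetramethyl-1,3,2-dioxaborolane | COCOc1cc(OC)cc(B2OC(C)(C)C(C)(C)O2)c1 | intermediate
5 | 3-methoxy-5-(methoxymethoxy)phenol | COCOc1cc(O)cc(OC)c1 | intermediate
6 | [3-methoxy-5-(methoxymethoxy)phenoxy]tri(propan-2-yl)silane | COCOc1cc(OC)cc(O[Si](C(C)C)(C(C)C)C(C)C)c1 | intermediate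
7 | N-methoxy-N-methylacetamide | CC(=O)N(C)OC | starting material
8 | [2-methoxy-6-(methoxymethoxy)-4-(triisopropylsilyloxy)phenyl]lithium | [Li]c1c(OC)cc(O[Si](C(C)C)(C(C)C)C(C)C)cc1OCOC | intermediate
9 | 1-[2-methoxy-6-(methoxymethoxy)-4-(triisopropylsilyloxy)phenyl]ethan-1-one | CC(=O)c1c(OC)cc(O[Si](C(C)C)(C(C)C)C(C)C)cc1OCOC | intermediate
10 | N,N-dimethylformamide dimethyl acetal | COC(OC)N(C)C | starting material
11 | (E)-3-(dimethylamino)-1-[2-methoxy-6-(methoxymethoxy)-4-(triisopropylsilyloxy)phenyl]prop-2-en-1-one | CN(C)/C=C/C(=O)c1c(OC)cc(O[Si](C(C)C)(C(C)C)C(C)C)cc1OCOC | intermediate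
12 | 5-methoxy-7-(triisopropylsilyloxy)-4H-chromen-4-one | COc1cc(O[Si](C(C)C)(C(C)C)C(C)C)cc2occc(=O)c12 | intermediate
13 | 8-iodo-5-methoxy-7-(triisopropylsilyloxy)-4H-chromen-4-one | COc1cc(O[Si](C(C)C)(C(C)C)C(C)C)c(I)c2occc(=O)c12 | intermediate
14 | 3-methylbut-2-enoyl chloride | CC(C)=CC(=O)Cl | starting material
15 | (4S)-4-benzyl-3-(3-methylbut-2-enoyl)-1,3-oxazolidin-2-one | CC(C)=CC(=O)N1[C@@H](Cc2ccccc2)COC1=O | intermediate
16 | 1-bromo-3-methylbut-2-ene (prenyl bromide) | CC(C)=CCBr | starting material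
17 | sodium (1Z)-1-[(4S)-4-benzyl-2-oxo-1,3-oxazolidin-3-yl]-3-methylbuta-1,3-dien-1-olate | [Na+].C=C(C)/C=C(\[O-])N1[C@@H](Cc2ccccc2)COC1=O | intermediate
18 | (4S)-4-benzyl-3-[(2S)-5-methyl-2-(prop-1-en-2-yl)hex-4-enoyl]-1,3-oxazolidin-2-one | CC(C)=CC[C@@H](C(C)=C)C(=O)N1[C@@H](Cc2ccccc2)COC1=O | intermediate
19 | (2S)-5-methyl-2-(prop-1-en-2-yl)hex-4-en-1-ol ((S)-lavandulol) | CC(C)=CC[C@@H](C(C)=C)CO | intermediate
20 | (3S)-3-(iodomethyl)-2,6-dimethylhepta-1,5-diene ((S)-lavandulyl iodide) | CC(C)=CC[C@@H](C(C)=C)CI | intermediate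
21 | (3-methoxyphenoxy)tri(propan-2-yl)silane | COc1cccc(O[Si](C(C)C)(C(C)C)C(C)C)c1 | intermediate
22 | [2-methoxy-4-(triisopropylsilyloxy)phenyl]lithium | COc1cc(O[Si](C(C)C)(C(C)C)C(C)C)ccc1[Li] | intermediate
23 | lithium triisopropoxy[2-methoxy-4-(triisopropylsilyloxy)phenyl]borate | [Li+].COc1cc(O[Si](C(C)C)(C(C)C)C(C)C)ccc1[B-](OC(C)C)(OC(C)C)OC(C)C | intermediate
24 | [2-methoxy-4-(triisopropylsilyloxy)phenyl]boronic acid | COc1cc(O[Si](C(C)C)(C(C)C)C(C)C)ccc1B(O)O | intermediate
25 | [(2S)-5-methyl-2-(prop-1-en-2-yl)hex-4-en-1-yl]zinc iodide | CC(C)=CC[C@@H](C(C)=C)C[Zn]I | intermediate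
26 | 5-methoxy-8-[(2R)-5-methyl-2-(prop-1-en-2-yl)hex-4-en-1-yl]-7-(triisopropylsilyloxy)-4H-chromen-4-one | COc1cc(O[Si](C(C)C)(C(C)C)C(C)C)c(C[C@@H](CC=C(C)C)C(C)=C)c2occc(=O)c12 | intermediate
27 | (2S)-5-methoxy-2-[2-methoxy-4-(triisopropylsilyloxy)phenyl]-8-[(2R)-5-methyl-2-(prop-1-en-2-yl)hex-4-en-1-yl]-7-(triisopropylsilyloxy)-2,3-dihydro-4H-chromen-4-one | C=C(C)[C@H](CC=C(C)C)Cc1c(O[Si](C(C)C)(C(C)C)C(C)C)cc(OC)c2c1O[C@H](c1ccc(O[Si](C(C)C)(C(C)C)C(C)C)cc1OC)CC2=O | intermediate
28 | (2S)-7-hydroxy-2-(4-hydroxy-2-methoxyphenyl)-5-methoxy-8-[(2R)-5-methyl-2-(prop-1-en-2-yl)hex-4-en-1-yl]-2,3-dihydro-4H-chromen-4-one | C=C(C)[C@H](CC=C(C)C)Cc1c(O)cc(OC)c2c1O[C@H](c1ccc(O)cc1OC)CC2=O | target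

## Step count and risks

Total step count: 16.
Longest linear sequence: 10 steps (steps 1–7, then 14–16).

**Step 14 (Negishi coupling).** The iodide is flanked by the ring oxygen and the bulky OTIPS group, and the alkylzinc is β-branched, so conversion may be poor or reduction of 13 may compete. The fallback sets out from 20 (with 13) and comes back at 26. Iodine–lithium exchange on 20 (t-BuLi, 2.1 equiv, Et2O/pentane, −78 °C) gives [(2S)-5-methyl-2-(prop-1-en-2-yl)hex-4-en-1-yl]lithium F4. Trapping with B-methoxy-9-BBN gives the borate lithium 9-methoxy-9-[(2S)-5-methyl-2-(prop-1-en-2-yl)hex-4-en-1-yl]-9-boranuidabicyclo[3.3.1]nonane F5. This is joined to 13 in a B-alkyl Suzuki–Miyaura coupling (PdCl2(dppf), aq. K3PO4, DMF/THF, rt) to give 26. The change replaces the heterogeneous zinc insertion and zinc-to-palladium transfer by a boron ate transfer that works on hindered aryl iodides at room temperature.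

**Step 15 (asymmetric 1,4-addition).** The chromone is electron-rich and hindered, the ortho-methoxy boronic acid can protodeboronate, and the ee and its sense are predicted rather than known. The fallback sets out from 26 (with 24) and comes back at 27. Phosphine-free [Rh(OH)(cod)]2 in dioxane/H2O, which is far more active, adds 24 without facial control to give (2RS)-5-methoxy-2-[2-methoxy-4-(triisopropylsilyloxy)phenyl]-8-[(2R)-5-methyl-2-(prop-1-en-2-yl)hex-4-en-1-yl]-7-(triisopropylsilyloxy)-2,3-dihydro-4H-chromen-4-one F6 as a roughly 1:1 pair of C2 epimers. A Noyori–Ikariya transfer hydrogenation used as a kinetic resolution (RuCl[(R,R)-TsDPEN](p-cymene), HCO2H/Et3N, rt, stopped near 50% conversion) then reduces only the (2R) epimer. This gives the cis alcohol (2R,4R)-5-methoxy-2-[2-methoxy-4-(triisopropylsilyloxy)phenyl]-8-[(2R)-5-methyl-2-(prop-1-en-2-yl)hex-4-en-1-yl]-7-(triisopropylsilyloxy)-3,4-dihydro-2H-chromen-4-ol F7, and the untouched (2S) ketone 27 is separated by chromatography.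

**Step 7 (C8 iodination).** C6 iodination may compete because OTIPS hinders C8. The fallback sets out from 9 and comes back at 13. Dilute HCl in MeOH at 0 °C removes only the carbonyl-chelated MOM group to give 1-[2-hydroxy-6-methoxy-4-(triisopropylsilyloxy)phenyl]ethan-1-one F1. Benzyltrimethylammonium dichloroiodate with NaHCO3 in CH2Cl2–MeOH iodinates ortho to the chelated phenol (the future C8) to give 1-[2-hydroxy-3-iodo-6-methoxy-4-(triisopropylsilyloxy)phenyl]ethan-1-one F2. Condensation with 10 (toluene, 90 °C) gives (E)-3-(dimethylamino)-1-[2-hydroxy-3-iodo-6-methoxy-4-(triisopropylsilyloxy)phenyl]prop-2-en-1-one F3, which closes to 13 with catalytic HCl in CH2Cl2. Here the regiochemistry is fixed by the free phenol before the pyranone ring exists.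

## Further compounds

F1 | step 7 | 1-[2-hydroxy-6-methoxy-4-(triisopropylsilyloxy)phenyl]ethan-1-one | CC(=O)c1c(O)cc(O[Si](C(C)C)(C(C)C)C(C)C)cc1OC
F2 | step 7 | 1-[2-hydroxy-3-iodo-6-methoxy-4-(triisopropylsilyloxy)phenyl]ethan-1-one | CC(=O)c1c(O)c(I)c(O[Si](C(C)C)(C(C)C)C(C)C)cc1OC
F3 | step 7 | (E)-3-(dimethylamino)-1-[2-hydroxy-3-iodo-6-methoxy-4-(triisopropylsilyloxy)phenyl]prop-2-en-1-one | CN(C)/C=C/C(=O)c1c(O)c(I)c(O[Si](C(C)C)(C(C)C)C(C)C)cc1OC
F4 | step 14 | [(2S)-5-methyl-2-(prop-1-en-2-yl)hex-4-en-1-yl]lithium | [Li]C[C@@H](CC=C(C)C)C(C)=C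
F5 | step 14 | lithium 9-methoxy-9-[(2S)-5-methyl-2-(prop-1-en-2-yl)hex-4-en-1-yl]-9-boranuidabicyclo[3.3.1]nonane | [Li+].CO[B-]1(C[C@@H](CC=C(C)C)C(C)=C)C2CCCC1CCC2
F6 | step 15 | (2RS)-5-methoxy-2-[2-methoxy-4-(triisopropylsilyloxy)phenyl]-8-[(2R)-5-methyl-2-(prop-1-en-2-yl)hex-4-en-1-yl]-7-(triisopropylsilyloxy)-2,3-dihydro-4H-chromen-4-one | C=C(C)[C@H](CC=C(C)C)Cc1c(O[Si](C(C)C)(C(C)C)C(C)C)cc(OC)c2c1OC(c1ccc(O[Si](C(C)C)(C(C)C)C(C)C)cc1OC)CC2=O
F7 | step 15 | (2R,4R)-5-methoxy-2-[2-methoxy-4-(triisopropylsilyloxy)phenyl]-8-[(2R)-5-methyl-2-(prop-1-en-2-yl)hex-4-en-1-yl]-7-(triisopropylsilyloxy)-3,4-dihydro-2H-chromen-4-ol | C=C(C)[C@H](CC=C(C)C)Cc1c(O[Si](C(C)C)(C(C)C)C(C)C)cc(OC)c2c1O[C@@H](c1ccc(O[Si](C(C)C)(C(C)C)C(C)C)cc1OC)C[C@H]2O
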